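**Retrosynthetic overview**

1. The target comes from its penta-silyl ether 35 by global desilylation; 35 comes from the 8-bromochroman 30 and the cinnamic Weinreb amide 32 (C8–C(=O) bond, bromination of ring A then Br–Li exchange and acylation).
2. The side-chain carbinol comes from an enone carbonyl by CBS reduction; the styryl C=C is a temporary unsaturation that makes this reduction selective and is hydrogenated together with the benzyl ethers.
3. Key disconnection: the pyran ring is cut at both of its bonds to ring A, O1–C8a and C4–C4a. This gives 3-(benzyloxy)-5-methoxybenzyne (from silyl triflate 11) and the open-chain silyloxy dienone 20. All four benzene rings are bought; the pyran ring is the only ring made, in that step, together with the C4 stereocentre.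
4. Enabling feature: O1 and C4 sit on adjacent carbons of ring A (C8a, C4a) and are tied together by C2–C3. C4 is β to the side-chain carbinol carbon, so at the ketone level it is a Michael acceptor carbon. The C5 oxygen flanks C4a, so an alkoxy-polarised aryne takes the C2 alkoxide at C8a and the C4a anion closes onto C4; the C2 aryl group and the peri C5 substituent relay C2 to C4 (2,4-trans).
5. C2 is set by catalytic asymmetric allylation of 4-(benzyloxy)benzaldehyde; the chain is assembled by cross-metathesis with an aryl divinyl ketone.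

Key step: step 11

**Remarks and assumptions.** Compounds 1, 12, 15 and 31 are taken as commercial. Chroman numbering (O1, C2, C3, C4, C4a, C5–C8, C8a) is used; Bn = benzyl, TMS = trimethylsilyl, TBS = tert-butyldimethylsilyl. The CIP descriptor of C4 switches between R and S along the route because substituent priorities change; the spatial arrangement (2,4-trans) is the same throughout, as the SMILES show.

**Route**

Step 1
Reactants: 1 2-hydroxy-4-methoxybenzaldehyde
Product: 2 2-(benzyloxy)-4-methoxybenzaldehyde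
Conditions: BnBr, K2CO3, DMF, 60 °C
Reagents that add atoms: benzyl bromide, BrCc1ccccc1
Why: Williamson ether synthesis on the only phenol; the benzyl ether is the future C5 oxygen substituent that will polarise the aryne.

Step 2
Reactants: 2 2-(benzyloxy)-4-methoxybenzaldehyde
Product: 4 2-(benzyloxy)-4-methoxyphenol, via aryl formate 3 (not isolated)
Conditions: mCPBA, CH2Cl2, 0 °C to rt; then K2CO3 (cat.), MeOH, rt
Reagents that add atoms: meta-chloroperoxybenzoic acid, OOC(=O)c1cccc(Cl)c1
Why: Baeyer–Villiger (Dakin-type) oxidation, in which the electron-rich aryl group migrates to oxygen to give the aryl formate, which methanolysis converts into the phenol.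

Step 3
Reactants: 4 2-(benzyloxy)-4-methoxyphenol
Product: 5 2-(benzyloxy)-4-methoxyphenyl N-isopropylcarbamate
Conditions: iPrNCO, Et3N (cat.), CH2Cl2, rt
Reagents that add atoms: isopropyl isocyanate, CC(C)N=C=O
Why: Base-catalysed addition of the phenol to the isocyanate gives the secondary carbamate, the directing group for the next step, which can later be removed under mild base.

Step 4
Reactants: 5 2-(benzyloxy)-4-methoxyphenyl N-isopropylcarbamate
Product: 9 2-(benzyloxy)-4-methoxy-6-(trimethylsilyl)phenyl N-isopropylcarbamate, via N-silyl carbamate 6 (not isolated), via aryllithium 7 (not isolated), via disilyl carbamate 8 (not isolated)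
Conditions: TBSOTf, TMEDA, Et2O, 0 °C to rt; then n-BuLi, TMEDA, −78 °C; then TMSCl, −78 °C to rt; aq. NaHSO4
Reagents that add atoms: chlorotrimethylsilane, C[Si](C)(C)Cl
Why: Directed ortho-metalation in which the N-silylated carbamate, a far stronger director than the two ethers, guides n-BuLi to the only position ortho to it, the aryllithium is trapped by TMSCl and the N-silyl group falls off at the acidic work-up.

Step 5
Reactants: 9 2-(benzyloxy)-4-methoxy-6-(trimethylsilyl)phenyl N-isopropylcarbamate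
Product: 11 2-(benzyloxy)-4-methoxy-6-(trimethylsilyl)phenyl trifluoromethanesulfonate, via phenol 10 (not isolated)
Conditions: Et2NH, DBU, MeCN, 40 °C; then PhNTf2, rt
Reagents that add atoms: N-phenylbis(trifluoromethanesulfonimide), O=S(=O)(N(c1ccccc1)S(=O)(=O)C(F)(F)F)C(F)(F)F
Why: Amine-mediated E1cB cleavage of the secondary carbamate (the isocyanate is scavenged by Et2NH) frees the phenoxide, which is triflated in the same flask to give the ortho-silylaryl triflate aryne precursor.

Step 6
Reactants: 12 4-(benzyloxy)benzaldehyde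
Product: 14 (1R)-1-[4-(benzyloxy)phenyl]but-3-en-1-ol, via stannyl ether 13 (not isolated)
Conditions: allylSnBu3, (R)-BINOL (20 mol%), Ti(OiPr)4 (10 mol%), 4 Å MS, CH2Cl2, −20 °C; then aq. NaHCO3
Reagents that add atoms: allyltributylstannane, C=CC[Sn](CCCC)(CCCC)CCCC
Why: Keck asymmetric allylation, in which the BINOL–titanium Lewis acid exposes one face of the aldehyde to the allylstannane; the (R)-ligand should give the (R)-carbinol, which becomes C2 of the target.

Step 7
Reactants: 12 4-(benzyloxy)benzaldehyde; 15 diethyl {2-[methoxy(methyl)amino]-2-oxoethyl}phosphonate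
Product: 16 (2E)-3-[4-(benzyloxy)phenyl]-N-methoxy-N-methylprop-2-enamide
Conditions: NaH, THF, 0 °C to rt
Reagents that add atoms: none
Why: Horner–Wadsworth–Emmons olefination with a stabilised phosphonate, which should give the (E)-alkene.

Step 8
Reactants: 16 (2E)-3-[4-(benzyloxy)phenyl]-N-methoxy-N-methylprop-2-enamide
Product: 18 (1E)-1-[4-(benzyloxy)phenyl]penta-1,4-dien-3-one, via magnesium chelate 17 (not isolated)
Conditions: vinylMgBr, THF, −78 to 0 °C; then cold 1 M HCl
Reagents that add atoms: vinylmagnesium bromide, C=C[Mg]Br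
Why: Weinreb ketone synthesis, in which the chelated tetrahedral adduct stops at mono-addition and the acidic quench keeps the freed amine protonated so that it cannot add to the new vinyl ketone.

Step 9
Reactants: 14 (1R)-1-[4-(benzyloxy)phenyl]but-3-en-1-ol; 18 (1E)-1-[4-(benzyloxy)phenyl]penta-1,4-dien-3-one
Product: 19 (1E,4E,7R)-1,7-bis[4-(benzyloxy)phenyl]-7-hydroxyhepta-1,4-dien-3-one
Conditions: second-generation Grubbs catalyst (5 mol%), CH2Cl2, 40 °C
Reagents that add atoms: none
Why: Olefin cross-metathesis of a terminal alkene with a vinyl ketone, expected to be E-selective; the styryl double bond is 1,2-disubstituted and conjugated on both sides and should not take part, and the carbinol centre is untouched.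

Step 10
Reactants: 19 (1E,4E,7R)-1,7-bis[4-(benzyloxy)phenyl]-7-hydroxyhepta-1,4-dien-3-one
Product: 20 (1E,4E,7R)-1,7-bis[4-(benzyloxy)phenyl]-7-[(trimethylsilyl)oxy]hepta-1,4-dien-3-one
Conditions: TMSCl, imidazole, CH2Cl2, 0 °C
Reagents that add atoms: chlorotrimethylsilane, C[Si](C)(C)Cl
Why: Silylation of the secondary alcohol; the trimethylsilyl ether is a latent alkoxide that fluoride can release without a proton source.

Step 11
Reactants: 20 (1E,4E,7R)-1,7-bis[4-(benzyloxy)phenyl]-7-[(trimethylsilyl)oxy]hepta-1,4-dien-3-one; 11 2-(benzyloxy)-4-methoxy-6-(trimethylsilyl)phenyl trifluoromethanesulfonate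
Product: 25 (3E)-1-[(2R,4R)-5-(benzyloxy)-2-[4-(benzyloxy)phenyl]-7-methoxychroman-4-yl]-4-[4-(benzyloxy)phenyl]but-3-en-2-one, via aryne 21 (not isolated), via potassium alkoxide 22 (not isolated), via aryl anion 23 (not isolated), via potassium enolate 24 (not isolated)
Conditions: KF, 18-crown-6, THF, 0 °C to rt (11 in moderate excess); then aq. NH4Cl
Reagents that add atoms: none
Why: Proposed new method: fluoride strips the O–SiMe3 group of 20 to give the proton-free alkoxide 22 and triggers 1,2-elimination of 11 to 3-(benzyloxy)-5-methoxybenzyne 21; 22 adds to the aryne carbon remote from the benzyloxy group (the future C8a), the resulting aryl anion 23 at C4a attacks the β-carbon of the proximal (E)-enone, and enolate 24 is protonated at work-up. The closest known reaction type is the tandem addition of a heteroatom nucleophile to a fluoride-generated aryne with intramolecular Michael capture of the aryl anion (9-substituted xanthenes from ortho-hydroxychalcones, indolines from sulfonamido enoates), here extended to an aliphatic alkoxide released from a silyl ether. The one ring closed is the pyran ring, by 6-exo-trig anionic conjugate addition after the intermolecular O-arylation. The new C4 stereocentre is controlled by C2: in the half-chair transition state the C2 aryl group is pseudo-equatorial and the enone arm at C4 goes pseudo-axial to avoid peri (allylic 1,3) strain with the C5 benzyloxy group, which should give the 2,4-trans chroman. The step needs regioselective addition to the aryne, secured by the inductive polarisation from the adjacent benzyloxy group (attack meta to it, anion ortho to it); it also needs C–C closure on the proximal enone, secured by ring size (the carbonyl or the styryl terminus would need an eight-membered or larger ring) and by the absence of any O–H donor that could protonate the aryl anion.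

Step 12
Reactants: 25 (3E)-1-[(2R,4R)-5-(benzyloxy)-2-[4-(benzyloxy)phenyl]-7-methoxychroman-4-yl]-4-[4-(benzyloxy)phenyl]but-3-en-2-one
Product: 27 (2S,3E)-1-[(2R,4S)-5-(benzyloxy)-2-[4-(benzyloxy)phenyl]-7-methoxychroman-4-yl]-4-[4-(benzyloxy)phenyl]but-3-en-2-ol, via catechol borate 26 (not isolated)
Conditions: (R)-2-methyl-CBS-oxazaborolidine (20 mol%), catecholborane, toluene, −78 °C; then MeOH, 1 M NaOH wash
Reagents that add atoms: none
Why: Corey–Bakshi–Shibata reduction, in which the ketone binds the oxazaborolidine with the styryl group as the large substituent and hydride is delivered to one carbonyl face, so the (R)-catalyst should give the (2S)-allylic alcohol (the (R)-carbinol of the target once the alkene is saturated) by reagent control, the remote C4 centre having little influence.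

Step 13
Reactants: 27 (2S,3E)-1-[(2R,4S)-5-(benzyloxy)-2-[4-(benzyloxy)phenyl]-7-methoxychroman-4-yl]-4-[4-(benzyloxy)phenyl]but-3-en-2-ol
Product: 28 (2R,4S)-4-[(2R)-2-hydroxy-4-(4-hydroxyphenyl)butyl]-2-(4-hydroxyphenyl)-7-methoxychroman-5-ol
Conditions: H2 (1 atm), 10% Pd/C, EtOAc–MeOH, rt
Reagents that add atoms: none
Why: Heterogeneous hydrogenation should saturate the styryl alkene and hydrogenolyse the three benzyl ethers in one operation, while the cyclic benzylic C2–O bond and the stereocentres are expected to survive at 1 atm.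

Step 14
Reactants: 28 (2R,4S)-4-[(2R)-2-hydroxy-4-(4-hydroxyphenyl)butyl]-2-(4-hydroxyphenyl)-7-methoxychroman-5-ol
Product: 29 (2R,4R)-5-(TBS-oxy)-4-[(2R)-2-(TBS-oxy)-4-[4-(TBS-oxy)phenyl]butyl]-2-[4-(TBS-oxy)phenyl]-7-methoxychroman
Conditions: TBSOTf, 2,6-lutidine, CH2Cl2, 0 °C to rt
Reagents that add atoms: tert-butyldimethylsilyl trifluoromethanesulfonate, CC(C)(C)[Si](C)(C)OS(=O)(=O)C(F)(F)F
Why: Exhaustive silylation of the three phenols and the secondary alcohol; the bulky silyl ether on C5 is also the steric shield of C6 in the next step.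

Step 15
Reactants: 29 (2R,4R)-5-(TBS-oxy)-4-[(2R)-2-(TBS-oxy)-4-[4-(TBS-oxy)phenyl]butyl]-2-[4-(TBS-oxy)phenyl]-7-methoxychroman
Product: 30 (2R,4R)-8-bromo-5-(TBS-oxy)-4-[(2R)-2-(TBS-oxy)-4-[4-(TBS-oxy)phenyl]butyl]-2-[4-(TBS-oxy)phenyl]-7-methoxychroman
Conditions: NBS (1.0 equiv), CH2Cl2, −78 to 0 °C, dark
Reagents that add atoms: N-bromosuccinimide, O=C1CCC(=O)N1Br
Why: Electrophilic aromatic bromination of the only trioxygenated ring, directed to C8 (between O1 and OMe) as in 5,7-dioxygenated flavans, because C6 is screened by the C5 silyloxy group that the peri C4 substituent pushes towards it.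

Step 16
Reactants: 31 4-[(tert-butyldimethylsilyl)oxy]benzaldehyde; 15 diethyl {2-[methoxy(methyl)amino]-2-oxoethyl}phosphonate
Product: 32 (2E)-3-[4-(TBS-oxy)phenyl]-N-methoxy-N-methylprop-2-enamide
Conditions: NaH, THF, 0 °C to rt
Reagents that add atoms: none
Why: Horner–Wadsworth–Emmons olefination with a stabilised phosphonate, which should give the (E)-alkene of the chalcone arm.

Step 17
Reactants: 30 (2R,4R)-8-bromo-5-(TBS-oxy)-4-[(2R)-2-(TBS-oxy)-4-[4-(TBS-oxy)phenyl]butyl]-2-[4-(TBS-oxy)phenyl]-7-methoxychroman; 32 (2E)-3-[4-(TBS-oxy)phenyl]-N-methoxy-N-methylprop-2-enamide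
Product: 35 (2E)-1-[(2R,4R)-5-(TBS-oxy)-4-[(2R)-2-(TBS-oxy)-4-[4-(TBS-oxy)phenyl]butyl]-2-[4-(TBS-oxy)phenyl]-7-methoxychroman-8-yl]-3-[4-(TBS-oxy)phenyl]prop-2-en-1-one, via aryllithium 33 (not isolated), via lithium chelate 34 (not isolated)
Conditions: t-BuLi (2.1 equiv), THF, −78 °C; then 32, −78 to 0 °C; then aq. NH4Cl
Reagents that add atoms: none
Why: Bromine–lithium exchange followed by acylation of the aryllithium with the Weinreb amide, whose chelated adduct collapses to the enone only at work-up, so the (E)-chalcone arm is installed at C8 in one operation.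

Step 18
Reactants: 35 (2E)-1-[(2R,4R)-5-(TBS-oxy)-4-[(2R)-2-(TBS-oxy)-4-[4-(TBS-oxy)phenyl]butyl]-2-[4-(TBS-oxy)phenyl]-7-methoxychroman-8-yl]-3-[4-(TBS-oxy)phenyl]prop-2-en-1-one
Product: 36 (2E)-1-[(2R,4S)-5-hydroxy-4-[(2R)-2-hydroxy-4-(4-hydroxyphenyl)butyl]-2-(4-hydroxyphenyl)-7-methoxychroman-8-yl]-3-(4-hydroxyphenyl)prop-2-en-1-one
Conditions: TBAF, AcOH, THF, 0 °C to rt
Reagents that add atoms: none
Why: Fluoride-mediated cleavage of all five silyl ethers, buffered with AcOH so that the chalcone and the C2 benzylic ether see neither strong base nor strong acid; no stereocentre is touched.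

**Compound list**

1 | 2-hydroxy-4-methoxybenzaldehyde | COc1ccc(C=O)c(O)c1 | starting material
2 | 2-(benzyloxy)-4-methoxybenzaldehyde | COc1ccc(C=O)c(OCc2ccccc2)c1 | intermediate
3 | 2-(benzyloxy)-4-methoxyphenyl formate | COc1ccc(OC=O)c(OCc2ccccc2)c1 | intermediate
4 | 2-(benzyloxy)-4-methoxyphenol | COc1ccc(O)c(OCc2ccccc2)c1 | intermediate
5 | 2-(benzyloxy)-4-methoxyphenyl N-isopropylcarbamate | COc1ccc(OC(=O)NC(C)C)c(OCc2ccccc2)c1 | intermediate
6 | 2-(benzyloxy)-4-methoxyphenyl N-(tert-butyldimethylsilyl)-N-isopropylcarbamate | COc1ccc(OC(=O)N(C(C)C)[Si](C)(C)C(C)(C)C)c(OCc2ccccc2)c1 | intermediate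
7 | 6-lithio derivative of 6 (lithium ortho to the carbamate) | COc1cc([Li])c(OC(=O)N(C(C)C)[Si](C)(C)C(C)(C)C)c(OCc2ccccc2)c1 | intermediate
8 | 2-(benzyloxy)-4-methoxy-6-(trimethylsilyl)phenyl N-(tert-butyldimethylsilyl)-N-isopropylcarbamate | COc1cc([Si](C)(C)C)c(OC(=O)N(C(C)C)[Si](C)(C)C(C)(C)C)c(OCc2ccccc2)c1 | intermediate
9 | 2-(benzyloxy)-4-methoxy-6-(trimethylsilyl)phenyl N-isopropylcarbamate | COc1cc([Si](C)(C)C)c(OC(=O)NC(C)C)c(OCc2ccccc2)c1 | intermediate
10 | 2-(benzyloxy)-4-methoxy-6-(trimethylsilyl)phenol | COc1cc([Si](C)(C)C)c(O)c(OCc2ccccc2)c1 | intermediate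
11 | 2-(benzyloxy)-4-methoxy-6-(trimethylsilyl)phenyl trifluoromethanesulfonate | COc1cc([Si](C)(C)C)c(OS(=O)(=O)C(F)(F)F)c(OCc2ccccc2)c1 | intermediate
12 | 4-(benzyloxy)benzaldehyde | O=Cc1ccc(OCc2ccccc2)cc1 | starting material
13 | tributyl{[(1R)-1-[4-(benzyloxy)phenyl]but-3-en-1-yl]oxy}stannane | CCCC[Sn](CCCC)(CCCC)O[C@@H](c1ccc(OCc2ccccc2)cc1)CC=C | intermediate
14 | (1R)-1-[4-(benzyloxy)phenyl]but-3-en-1-ol | O[C@@H](c1ccc(OCc2ccccc2)cc1)CC=C | intermediate
15 | diethyl {2-[methoxy(methyl)amino]-2-oxoethyl}phosphonate | CCOP(=O)(CC(=O)N(C)OC)OCC | starting material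
16 | (2E)-3-[4-(benzyloxy)phenyl]-N-methoxy-N-methylprop-2-enamide | CON(C)C(=O)/C=C/c1ccc(OCc2ccccc2)cc1 | intermediate
17 | bromomagnesium alkoxide of the vinyl adduct of 16 (tetrahedral chelate) | C=CC(O[Mg]Br)(N(C)OC)/C=C/c1ccc(OCc2ccccc2)cc1 | intermediate
18 | (1E)-1-[4-(benzyloxy)phenyl]penta-1,4-dien-3-one | C=CC(=O)/C=C/c1ccc(OCc2ccccc2)cc1 | intermediate
19 | (1E,4E,7R)-1,7-bis[4-(benzyloxy)phenyl]-7-hydroxyhepta-1,4-dien-3-one | O[C@@H](c1ccc(OCc2ccccc2)cc1)C/C=C/C(=O)/C=C/c1ccc(OCc2ccccc2)cc1 | intermediate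
20 | (1E,4E,7R)-1,7-bis[4-(benzyloxy)phenyl]-7-[(trimethylsilyl)oxy]hepta-1,4-dien-3-one | C[Si](C)(C)O[C@@H](c1ccc(OCc2ccccc2)cc1)C/C=C/C(=O)/C=C/c1ccc(OCc2ccccc2)cc1 | intermediate
21 | 3-(benzyloxy)-5-methoxybenzyne | COC1=CC#CC(OCc2ccccc2)=C1 | intermediate
22 | potassium (1R,3E,6E)-1,7-bis[4-(benzyloxy)phenyl]-5-oxohepta-3,6-dien-1-olate | [K+].[O-][C@@H](c1ccc(OCc2ccccc2)cc1)C/C=C/C(=O)/C=C/c1ccc(OCc2ccccc2)cc1 | intermediate
23 | potassium 2-(benzyloxy)-6-{[(1R,3E,6E)-1,7-bis[4-(benzyloxy)phenyl]-5-oxohepta-3,6-dien-1-yl]oxy}-4-methoxybenzen-1-ide | [K+].COc1cc(OCc2ccccc2)[c-]c(c1)O[C@@H](c1ccc(OCc2ccccc2)cc1)C/C=C/C(=O)/C=C/c1ccc(OCc2ccccc2)cc1 | intermediate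
24 | potassium enolate of 25 | [K+].COc1cc(OCc3ccccc3)c2c(c1)O[C@@H](c1ccc(OCc3ccccc3)cc1)C[C@@H]2C=C([O-])/C=C/c1ccc(OCc3ccccc3)cc1 | intermediate
25 | (3E)-1-[(2R,4R)-5-(benzyloxy)-2-[4-(benzyloxy)phenyl]-7-methoxychroman-4-yl]-4-[4-(benzyloxy)phenyl]but-3-en-2-one (2,4-trans) | COc1cc(OCc3ccccc3)c2c(c1)O[C@@H](c1ccc(OCc3ccccc3)cc1)C[C@@H]2CC(=O)/C=C/c1ccc(OCc3ccccc3)cc1 | intermediate
26 | catechol borate (2-alkoxy-1,3,2-benzodioxaborole) of 27 | COc1cc(OCc3ccccc3)c2c(c1)O[C@@H](c1ccc(OCc3ccccc3)cc1)C[C@@H]2C[C@H](OB1Oc3ccccc3O1)/C=C/c1ccc(OCc3ccccc3)cc1 | intermediate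
27 | (2S,3E)-1-[(2R,4S)-5-(benzyloxy)-2-[4-(benzyloxy)phenyl]-7-methoxychroman-4-yl]-4-[4-(benzyloxy)phenyl]but-3-en-2-ol | COc1cc(OCc3ccccc3)c2c(c1)O[C@@H](c1ccc(OCc3ccccc3)cc1)C[C@@H]2C[C@H](O)/C=C/c1ccc(OCc3ccccc3)cc1 | intermediate
28 | (2R,4S)-4-[(2R)-2-hydroxy-4-(4-hydroxyphenyl)butyl]-2-(4-hydroxyphenyl)-7-methoxychroman-5-ol | COc1cc(O)c2c(c1)O[C@@H](c1ccc(O)cc1)C[C@@H]2C[C@H](O)CCc1ccc(O)cc1 | intermediate
29 | tetrakis-TBS ether of 28, (2R,4R), side chain (2R) | COc1cc(O[Si](C)(C)C(C)(C)C)c2c(c1)O[C@@H](c1ccc(O[Si](C)(C)C(C)(C)C)cc1)C[C@@H]2C[C@H](O[Si](C)(C)C(C)(C)C)CCc1ccc(O[Si](C)(C)C(C)(C)C)cc1 | intermediate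
30 | 8-bromo derivative of 29, (2R,4R), side chain (2R) | COc1cc(O[Si](C)(C)C(C)(C)C)c2c(c1Br)O[C@@H](c1ccc(O[Si](C)(C)C(C)(C)C)cc1)C[C@@H]2C[C@H](O[Si](C)(C)C(C)(C)C)CCc1ccc(O[Si](C)(C)C(C)(C)C)cc1 | intermediate
31 | 4-[(tert-butyldimethylsilyl)oxy]benzaldehyde | O=Cc1ccc(O[Si](C)(C)C(C)(C)C)cc1 | starting material
32 | (2E)-3-{4-[(tert-butyldimethylsilyl)oxy]phenyl}-N-methoxy-N-methylprop-2-enamide | CON(C)C(=O)/C=C/c1ccc(O[Si](C)(C)C(C)(C)C)cc1 | intermediate
33 | 8-lithio derivative of 29 | COc1cc(O[Si](C)(C)C(C)(C)C)c2c(c1[Li])O[C@@H](c1ccc(O[Si](C)(C)C(C)(C)C)cc1)C[C@@H]2C[C@H](O[Si](C)(C)C(C)(C)C)CCc1ccc(O[Si](C)(C)C(C)(C)C)cc1 | intermediate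
34 | lithium alkoxide of the adduct of 33 with 32 (tetrahedral chelate) | COc1cc(O[Si](C)(C)C(C)(C)C)c2c(c1C(O[Li])(N(C)OC)/C=C/c1ccc(O[Si](C)(C)C(C)(C)C)cc1)O[C@@H](c1ccc(O[Si](C)(C)C(C)(C)C)cc1)C[C@@H]2C[C@H](O[Si](C)(C)C(C)(C)C)CCc1ccc(O[Si](C)(C)C(C)(C)C)cc1 | intermediate
35 | pentakis-TBS ether of the target, (2R,4R), side chain (2R), (E)-enone | COc1cc(O[Si](C)(C)C(C)(C)C)c2c(c1C(=O)/C=C/c1ccc(O[Si](C)(C)C(C)(C)C)cc1)O[C@@H](c1ccc(O[Si](C)(C)C(C)(C)C)cc1)C[C@@H]2C[C@H](O[Si](C)(C)C(C)(C)C)CCc1ccc(O[Si](C)(C)C(C)(C)C)cc1 | intermediate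
36 | (2E)-1-[(2R,4S)-5-hydroxy-4-[(2R)-2-hydroxy-4-(4-hydroxyphenyl)butyl]-2-(4-hydroxyphenyl)-7-methoxychroman-8-yl]-3-(4-hydroxyphenyl)prop-2-en-1-one | COc1cc(O)c2c(c1C(=O)/C=C/c1ccc(O)cc1)O[C@@H](c1ccc(O)cc1)C[C@@H]2C[C@H](O)CCc1ccc(O)cc1 | target

**Step count**

Total: 18 steps. Longest linear sequence: 12 steps (steps 1–5, 11–15, 17, 18).

**Steps most likely to fail, with fallbacks**

Step 11 (proposed new method). Three processes may defeat it: the free alkoxide may fragment by vinylogous retro-aldol cleavage or eliminate before it meets the aryne; the aryl anion may be protonated, or the product enolate arylated by a second aryne, instead of clean ring closure; and the facial selectivity at C4 may be poor. The fallback makes the same two bonds one after the other by known reactions, so that alkoxide and enone never coexist. It sets out from 5 (through 6 and 7 as in step 4), 14 and 18 and comes back to the route at 25. The aryllithium 7 is quenched with I2 instead of TMSCl to give 2-(benzyloxy)-6-iodo-4-methoxyphenyl N-(tert-butyldimethylsilyl)-N-isopropylcarbamate F1, which loses the N-silyl group at work-up to give 2-(benzyloxy)-6-iodo-4-methoxyphenyl N-isopropylcarbamate F2. Et2NH/DBU and then PhNTf2, as in step 5, give through 2-(benzyloxy)-6-iodo-4-methoxyphenol F3 the triflate 2-(benzyloxy)-6-iodo-4-methoxyphenyl trifluoromethanesulfonate F4. Copper-catalysed Ullmann-type etherification of the iodide with alcohol 14 (CuI, 3,4,7,8-tetramethyl-1,10-phenanthroline, Cs2CO3, toluene, 80 °C; the carbinol C–O bond is not touched, so C2 is retained) should give 2-(benzyloxy)-6-{[(1R)-1-[4-(benzyloxy)phenyl]but-3-en-1-yl]oxy}-4-methoxyphenyl trifluoromethanesulfonate F5. Cross-metathesis with 18 as in step 9 should give 2-(benzyloxy)-6-{[(1R,3E,6E)-1,7-bis[4-(benzyloxy)phenyl]-5-oxohepta-3,6-dien-1-yl]oxy}-4-methoxyphenyl trifluoromethanesulfonate F6. An intramolecular reductive Heck reaction of the aryl triflate (Pd(OAc)2, 1,3-bis(diphenylphosphino)propane, HCO2Na, DMF, 80 °C; 6-exo carbopalladation of the enone, then formate reduction) closes the C4–C4a bond and gives 25, with the same peri-strain argument for the 2,4-trans isomer.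

Step 15. The bromination may lose site selectivity (attack at C6, or twofold bromination of ring A). The fallback replaces electrophilic substitution by directed ortho-lithiation. It sets out from 29 and comes back to the route at 33 and so at 35. With n-BuLi/TMEDA in THF at 0 °C, C8–H lies between two coordinating ether oxygens (O1 and OMe), whereas C6–H is flanked by the bulky, poorly coordinating silyl ether, so deprotonation should give 33 directly; this is acylated with 32 as in step 17. No new compound is made.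

Step 13. The allylic C–O bond may be lost by hydrogenolysis, the allylic alcohol may isomerise to the ketone on palladium hydride, or the pyran C2–O bond may open once the para-phenol is free. The fallback separates alkene reduction from debenzylation. It sets out from 27 and comes back to the route at 28. Diimide reduction (2-nitrobenzenesulfonylhydrazide, Et3N, CH2Cl2, rt) saturates the styryl alkene without a metal and should give (2R)-1-[(2R,4S)-5-(benzyloxy)-2-[4-(benzyloxy)phenyl]-7-methoxychroman-4-yl]-4-[4-(benzyloxy)phenyl]butan-2-ol F7; the three benzyl ethers are then removed by transfer hydrogenolysis (Pd(OH)2/C, cyclohexa-1,4-diene, EtOH, rt) to give 28.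

**Further compounds**

F1 | step 11 | 2-(benzyloxy)-6-iodo-4-methoxyphenyl N-(tert-butyldimethylsilyl)-N-isopropylcarbamate | COc1cc(I)c(OC(=O)N(C(C)C)[Si](C)(C)C(C)(C)C)c(OCc2ccccc2)c1
F2 | step 11 | 2-(benzyloxy)-6-iodo-4-methoxyphenyl N-isopropylcarbamate | COc1cc(I)c(OC(=O)NC(C)C)c(OCc2ccccc2)c1
F3 | step 11 | 2-(benzyloxy)-6-iodo-4-methoxyphenol | COc1cc(I)c(O)c(OCc2ccccc2)c1
F4 | step 11 | 2-(benzyloxy)-6-iodo-4-methoxyphenyl trifluoromethanesulfonate | COc1cc(I)c(OS(=O)(=O)C(F)(F)F)c(OCc2ccccc2)c1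
F5 | step 11 | 2-(benzyloxy)-6-{[(1R)-1-[4-(benzyloxy)phenyl]but-3-en-1-yl]oxy}-4-methoxyphenyl trifluoromethanesulfonate | COc1cc(OCc2ccccc2)c(OS(=O)(=O)C(F)(F)F)c(c1)O[C@@H](c1ccc(OCc2ccccc2)cc1)CC=C
F6 | step 11 | 2-(benzyloxy)-6-{[(1R,3E,6E)-1,7-bis[4-(benzyloxy)phenyl]-5-oxohepta-3,6-dien-1-yl]oxy}-4-methoxyphenyl trifluoromethanesulfonate | COc1cc(OCc2ccccc2)c(OS(=O)(=O)C(F)(F)F)c(c1)O[C@@H](c1ccc(OCc2ccccc2)cc1)C/C=C/C(=O)/C=C/c1ccc(OCc2ccccc2)cc1
F7 | step 13 | (2R)-1-[(2R,4S)-5-(benzyloxy)-2-[4-(benzyloxy)phenyl]-7-methoxychroman-4-yl]-4-[4-(benzyloxy)phenyl]butan-2-ol | COc1cc(OCc3ccccc3)c2c(c1)O[C@@H](c1ccc(OCc3ccccc3)cc1)C[C@@H]2C[C@H](O)CCc1ccc(OCc3ccccc3)cc1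
F0 | step 15 | none | none
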